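**Charge ratio.** Violet and red each hold 1000 substrate per free catalyst charged. Free catalyst returns with each product, so product counts the turns of the catalyst.

common to all: free catalyst 0.10 mM
- ash: substrate 0.050 M; partner 0.30 M; temperature 5 °C; run made earlier
- red: substrate 0.10 M; partner 0.300 M; temperature −10 °C; time 30 h
- violet: substrate 0.10 M; partner 0.300 M; temperature 5 °C; time 30 h

ash run (percent of the substrate charged): time / h: product / % = 0.667: 1.6; 2.00: 6.6; 3.00: 9.5; 5.00: 16.7; 6.00: 18.6; 10.0: 30.7

(readings scatter by 0.5 percentage points)

- steps thought possible: substrate + catalyst intermediate A -> catalyst intermediate B; catalyst intermediate B -> free catalyst + product; partner -> decomposed reagent; partner + free catalyst <-> catalyst intermediate A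
- the earlier runs do not show what temperature does; that part of a forecast is a guess

1. which one finishes higher in amount of product, in percent of the substrate charged ("neither" within 2 percentage points) (red / violet / neither)
2. amount of product at the end, in percent of the substrate charged, red
3. amount of product at the end, in percent of the substrate charged, violet

**Turn rate.** The ash flask made 30.7% of its substrate in 10.0 h, which is 15.4 h⁻¹ in product per catalyst charged, the turn rate (turnover frequency). The ash rate sagged by 16.2% between the two halves of the run, close to the 16.8% of a first-order course with the same end. Violet has twice the ash substrate, and the ash readings come from a single substrate charge. This reckoning carries the ash turn rate over to violet unchanged, as a choice.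

**Two times.** Two times remain: the 30 h allowed, and the emptying time, the substrate charge over catalyst charge times turn rate. For violet the emptying time is 65.1 h, so their ratio gives 46.1% of the charge. Temperature is a guess: a 4-fold slowing makes the red emptying time 261 h, giving red 11.5%, less than violet.

**Forecast, result.** The forecast says violet, with red 15% and violet 55%, above this reckoning: “Allowing for partner decay, I take about 55%”. The flasks give violet 49.9% and red 15.5%.

    substrate + catalyst intermediate A → catalyst intermediate B (k = 840 M⁻¹ h⁻¹, Ea = 58.0 kJ mol⁻¹)
    catalyst intermediate B → free catalyst + product (k = 120 h⁻¹, Ea = 79.0 kJ mol⁻¹)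
    partner → decomposed reagent (k = 0.0140 h⁻¹, Ea = 97.0 kJ mol⁻¹)
    partner + free catalyst ⇌ catalyst intermediate A (K = 260 M⁻¹, k = 130 M⁻¹ h⁻¹, Ea = 44.0 kJ mol⁻¹, ΔH = 12.0 kJ mol⁻¹)
    (constants at 5 °C)

**Less catalyst.** Over 30 h, violet averaged a turn rate of 16.6 h⁻¹ and red 5.17 h⁻¹, so cooling slowed the flask 3.21-fold. The neighbour flask is red with 60.0% of the catalyst charge. At the red turn rate its emptying time is 322 h, which over 30 h gives 9.32%. That neighbour flask holds 9.45% of product.

The data come from a simulation for an exercise; noise was put on by code.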